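## Retrosynthetic overview

1. The strategy rests on ring A. It is a para-disubstituted benzene with the diaryl ether oxygen at C4 and the CH2 of an allyl group at C1. An alkynyl ether and a 2-pyrone-5-carboxylate leave exactly this 1,4-O/C pattern after (4+2) addition and loss of CO2.
2. Ring A is cut at C4–C5 and C3–C2. An ethynyl ether on the C3 oxygen of ring B plus methyl coumalate give a methyl 4-aryloxybenzoate.
3. The ester at C1 of ring A becomes the third allyl group (CO2Me → CH2OH → CH2Br → CH2–CH=CH2). The two O-methyl groups on rings B and C are removed last.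
4. The ethynyl ether comes from magnolol. Monomethylation breaks the symmetry, iodination at C3 and I → OH exchange place the third oxygen, and trichloroethylene then n-BuLi build the O–C≡CH unit.
5. Ring order: rings B and C and their C1–C1' bond are bought with magnolol, and ring A is the only ring formed.

Key step: step 7

Remark on the chemistry: the target has no stereocentre and its 2,2'-dioxygenated biaryl axis is taken as freely rotating, so no stereocontrol is planned; locants are ring B C1 (biaryl bond), C2 (O), C3 (O to ring A), C5 (allyl), ring C primed, ring A C1 (CH2) and C4 (O).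

## Route

Step 1
Reactants: 1 magnolol (5,5'-diallylbiphenyl-2,2'-diol)
Product: 2 2-O-methylmagnolol (5,5'-diallyl-2'-methoxybiphenyl-2-ol)
Conditions: MeI (1.0 equiv), K2CO3 (1.0 equiv), acetone, rt → 40 °C
Reagents that add atoms: iodomethane, CI
Why: Williamson ether synthesis on a 2,2'-biphenol, whose first proton is far more acidic than the second because the monoanion is held by an intramolecular hydrogen bond, so that one equivalent of base and of MeI should stop at the monoether and break the symmetry of 1.

Step 2
Reactants: 2 2-O-methylmagnolol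
Product: 3 5,5'-diallyl-3-iodo-2'-methoxybiphenyl-2-ol
Conditions: I2 (1.0 equiv), KI, 25% aq NH3, MeOH, 0 °C → rt
Reagents that add atoms: iodine, II
Why: Electrophilic aromatic iodination of a phenolate: only ring B carries a free OH, its C1 and C5 positions are occupied so that C3 is the sole activated site, and I2 in aqueous ammonia is too weak an electrophile to add to the terminal alkenes or to attack the anisole ring C.

Step 3
Reactants: 3 5,5'-diallyl-3-iodo-2'-methoxybiphenyl-2-ol
Product: 4 5,5'-diallyl-3-iodo-2,2'-dimethoxybiphenyl
Conditions: MeI (3 equiv), K2CO3 (3 equiv), DMF, rt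
Reagents that add atoms: iodomethane, CI
Why: Williamson ether synthesis in which the small electrophile reaches the flanked phenolate and carbonate is too weak a base to move the allyl double bonds into conjugation.

Step 4
Reactants: 4 5,5'-diallyl-3-iodo-2,2'-dimethoxybiphenyl
Product: 7 5,5'-diallyl-2,2'-dimethoxybiphenyl-3-ol, via arylmagnesium chloride 5 (not isolated), via dimethyl arylboronate 6 (not isolated)
Conditions: iPrMgCl·LiCl (1.2 equiv), THF, 0 °C; B(OMe)3, 0 °C → rt; 30% H2O2, aq NaOH, 0 °C
Reagents that add atoms: hydrogen peroxide, OO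
Why: Iodine–magnesium exchange with the turbo-Grignard reagent, trapping by the borate and oxidative 1,2-migration of the aryl group from boron to oxygen (boronate oxidation) replace I by OH in one flask, the arylmagnesium being too weakly basic to metalate the allylic CH2 groups and alkaline H2O2 leaving unactivated alkenes alone.

Step 5
Reactants: 7 5,5'-diallyl-2,2'-dimethoxybiphenyl-3-ol; 8 trichloroethylene
Product: 10 5,5'-diallyl-3-{[(E)-1,2-dichlorovinyl]oxy}-2,2'-dimethoxybiphenyl, via dichloroacetylene 9 (not isolated)
Conditions: 8 (2 equiv), K2CO3, DMF, 70 °C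
Reagents that add atoms: none
Why: Elimination–addition route to aryl 1,2-dichlorovinyl ethers: carbonate strips HCl from 8, the phenolate of 7 adds to the dichloroacetylene so formed and anti protonation of the vinyl anion sets the E geometry, while the mild base leaves the allyl groups in place.

Step 6
Reactants: 10 5,5'-diallyl-3-{[(E)-1,2-dichlorovinyl]oxy}-2,2'-dimethoxybiphenyl
Product: 13 5,5'-diallyl-3-(ethynyloxy)-2,2'-dimethoxybiphenyl, via chloroethynyl ether 11 (not isolated), via lithium aryloxyacetylide 12 (not isolated)
Conditions: n-BuLi (2.2 equiv), Et2O, −78 → −40 °C; H2O, −78 → 0 °C; short plug of basic Al2O3, used at once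
Reagents that add atoms: none
Why: Dichlorovinyl ether route to ynol ethers: n-BuLi removes the acidified vinylic proton with loss of LiCl, a second equivalent performs chlorine–lithium exchange on the chloroalkyne and water protonates the acetylide, all of it much faster at −78 °C than metalation of the allylic CH2 groups, and an aryl ynol ether has no β-hydrogen on the oxygen substituent through which it could fragment to a ketene.

Step 7
Reactants: 13 5,5'-diallyl-3-(ethynyloxy)-2,2'-dimethoxybiphenyl; 14 methyl coumalate (methyl 2-oxo-2H-pyran-5-carboxylate)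
Product: 16 methyl 4-[(5,5'-diallyl-2,2'-dimethoxybiphenyl-3-yl)oxy]benzoate, via bridged lactone 15 (not isolated)
Conditions: 14 (1.5 equiv), BHT (cat.), PhMe, 120 °C, sealed tube
Reagents that add atoms: none
Why: Inverse-electron-demand Diels–Alder reaction followed by retro-Diels–Alder loss of CO2: the diene C3=C4–C5=C6 of 14, made electron-poor by the lactone carbonyl and the C5 ester, takes up the electron-rich C≡C of 13 in a concerted but asynchronous (4+2) addition in which the terminal alkyne carbon, the nucleophilic end of the ynol ether, runs ahead in bonding to C6 (β to the ester, vinylogous to the lactone carbonyl) while the oxygen-bearing carbon bonds to C3. The resulting 2-oxabicyclo[2.2.2]octadienone 15 expels CO2 at the reaction temperature and is aromatic at once, with no oxidation or elimination step needed. Ring A is therefore closed by an intermolecular (4+2) cycloaddition that makes its C4–C5 and C3–C2 bonds, C4 and C3 being the former alkyne carbons and C5, C6, C1 and C2 the former pyrone carbons C3, C4, C5 and C6. The closest known chemistry is the reaction of methyl coumalate and other 2-pyrone carboxylates with alkoxyalkynes, ynamines, enol ethers and ketene acetals, which delivers para-substituted benzoates. No stereocentre has to be controlled, because the two bridgehead centres of racemic 15 disappear on aromatisation. The step needs para regiochemistry, which the matched polarisation of the ynol ether and C6 secures, and chemoselectivity for the alkyne over the two allyl groups, which follows from the much higher HOMO of the ynol ether (unactivated terminal alkenes add to 14 only at far higher temperature).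

Step 8
Reactants: 16 methyl 4-[(5,5'-diallyl-2,2'-dimethoxybiphenyl-3-yl)oxy]benzoate
Product: 17 {4-[(5,5'-diallyl-2,2'-dimethoxybiphenyl-3-yl)oxy]phenyl}methanol
Conditions: iBu2AlH (DIBAL-H, 2.5 equiv), CH2Cl2, −78 → 0 °C; aq potassium sodium tartrate
Reagents that add atoms: none
Why: Ester reduction with an aluminium hydride: two hydride transfers take the benzoate to the primary benzylic alcohol at low temperature, where hydroalumination of terminal alkenes does not compete and the aryl ethers are inert.

Step 9
Reactants: 17 {4-[(5,5'-diallyl-2,2'-dimethoxybiphenyl-3-yl)oxy]phenyl}methanol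
Product: 18 5,5'-diallyl-3-[4-(bromomethyl)phenoxy]-2,2'-dimethoxybiphenyl
Conditions: CBr4, PPh3, CH2Cl2, 0 °C
Reagents that add atoms: tetrabromomethane, BrC(Br)(Br)Br
Why: Appel reaction: PPh3 and CBr4 activate the primary benzylic alcohol and bromide displaces it in an SN2 step under essentially neutral conditions that leave alkenes and aryl ethers untouched.

Step 10
Reactants: 18 5,5'-diallyl-3-[4-(bromomethyl)phenoxy]-2,2'-dimethoxybiphenyl; 19 vinylmagnesium bromide
Product: 20 5,5'-diallyl-3-(4-allylphenoxy)-2,2'-dimethoxybiphenyl (di-O-methylisodunnianol)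
Conditions: 19 (1.5 equiv), CuI (10 mol %), 2,2'-bipyridyl (10 mol %), THF, −20 °C → rt
Reagents that add atoms: none
Why: Copper-catalysed cross-coupling of a Grignard reagent with a benzylic halide: a vinylcopper species made in situ displaces the primary benzylic bromide and forms the CH2–CH= bond of the third allyl group, a standard way from benzyl bromides to allylarenes.

Step 11
Reactants: 20 5,5'-diallyl-3-(4-allylphenoxy)-2,2'-dimethoxybiphenyl
Product: 22 isodunnianol (5,5'-diallyl-3-(4-allylphenoxy)biphenyl-2,2'-diol), via bis(dibromoboryl) ether 21 (not isolated)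
Conditions: BBr3 (3 equiv), CH2Cl2, −78 → 0 °C; H2O
Reagents that add atoms: none
Why: Lewis-acid cleavage of aryl methyl ethers with BBr3: boron binds each methoxy oxygen and bromide attacks the methyl carbon in an SN2 step, which is impossible at the sp2 carbons of the diaryl ether, and at low temperature para-allyl groups are known to survive in biphenyl neolignan methyl ethers, hydrolysis of 21 then freeing both phenols.

## Compound list

1 | magnolol (5,5'-diallylbiphenyl-2,2'-diol) | C=CCc1ccc(O)c(-c2cc(CC=C)ccc2O)c1 | starting material
2 | 2-O-methylmagnolol (5,5'-diallyl-2'-methoxybiphenyl-2-ol) | C=CCc1ccc(OC)c(-c2cc(CC=C)ccc2O)c1 | intermediate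
3 | 5,5'-diallyl-3-iodo-2'-methoxybiphenyl-2-ol | C=CCc1ccc(OC)c(-c2cc(CC=C)cc(I)c2O)c1 | intermediate
4 | 5,5'-diallyl-3-iodo-2,2'-dimethoxybiphenyl | C=CCc1ccc(OC)c(-c2cc(CC=C)cc(I)c2OC)c1 | intermediate
5 | (5,5'-diallyl-2,2'-dimethoxybiphenyl-3-yl)magnesium chloride (LiCl complex, not isolated) | C=CCc1ccc(OC)c(-c2cc(CC=C)cc([Mg]Cl)c2OC)c1 | intermediate
6 | dimethyl (5,5'-diallyl-2,2'-dimethoxybiphenyl-3-yl)boronate (not isolated) | C=CCc1ccc(OC)c(-c2cc(CC=C)cc(B(OC)OC)c2OC)c1 | intermediate
7 | 5,5'-diallyl-2,2'-dimethoxybiphenyl-3-ol | C=CCc1ccc(OC)c(-c2cc(CC=C)cc(O)c2OC)c1 | intermediate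
8 | trichloroethylene | ClC=C(Cl)Cl | starting material
9 | dichloroacetylene (not isolated) | ClC#CCl | intermediate
10 | 5,5'-diallyl-3-{[(E)-1,2-dichlorovinyl]oxy}-2,2'-dimethoxybiphenyl | Cl/C=C(Cl)\Oc1cc(CC=C)cc(-c2cc(CC=C)ccc2OC)c1OC | intermediate
11 | 5,5'-diallyl-3-[(chloroethynyl)oxy]-2,2'-dimethoxybiphenyl (not isolated) | ClC#COc1cc(CC=C)cc(-c2cc(CC=C)ccc2OC)c1OC | intermediate
12 | lithium [(5,5'-diallyl-2,2'-dimethoxybiphenyl-3-yl)oxy]acetylide (not isolated) | [Li]C#COc1cc(CC=C)cc(-c2cc(CC=C)ccc2OC)c1OC | intermediate
13 | 5,5'-diallyl-3-(ethynyloxy)-2,2'-dimethoxybiphenyl | C#COc1cc(CC=C)cc(-c2cc(CC=C)ccc2OC)c1OC | intermediate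
14 | methyl coumalate (methyl 2-oxo-2H-pyran-5-carboxylate) | COC(=O)C1=COC(=O)C=C1 | starting material
15 | methyl 8-[(5,5'-diallyl-2,2'-dimethoxybiphenyl-3-yl)oxy]-3-oxo-2-oxabicyclo[2.2.2]octa-5,7-diene-6-carboxylate (racemic, one enantiomer drawn, not isolated) | O=C1O[C@@H]2C=C(Oc3cc(CC=C)cc(-c4cc(CC=C)ccc4OC)c3OC)[C@H]1C=C2C(=O)OC | intermediate
16 | methyl 4-[(5,5'-diallyl-2,2'-dimethoxybiphenyl-3-yl)oxy]benzoate | COC(=O)c1ccc(Oc2cc(CC=C)cc(-c3cc(CC=C)ccc3OC)c2OC)cc1 | intermediate
17 | {4-[(5,5'-diallyl-2,2'-dimethoxybiphenyl-3-yl)oxy]phenyl}methanol | OCc1ccc(Oc2cc(CC=C)cc(-c3cc(CC=C)ccc3OC)c2OC)cc1 | intermediate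
18 | 5,5'-diallyl-3-[4-(bromomethyl)phenoxy]-2,2'-dimethoxybiphenyl | BrCc1ccc(Oc2cc(CC=C)cc(-c3cc(CC=C)ccc3OC)c2OC)cc1 | intermediate
19 | vinylmagnesium bromide | C=C[Mg]Br | starting material
20 | 5,5'-diallyl-3-(4-allylphenoxy)-2,2'-dimethoxybiphenyl | C=CCc1ccc(Oc2cc(CC=C)cc(-c3cc(CC=C)ccc3OC)c2OC)cc1 | intermediate
21 | 5,5'-diallyl-3-(4-allylphenoxy)biphenyl-2,2'-diyl bis(dibromoborinate) (not isolated) | C=CCc1ccc(Oc2cc(CC=C)cc(-c3cc(CC=C)ccc3OB(Br)Br)c2OB(Br)Br)cc1 | intermediate
22 | isodunnianol | C=CCc1ccc(Oc2cc(CC=C)cc(-c3cc(CC=C)ccc3O)c2O)cc1 | target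

## Step count and risks

Total step count: 11. Longest linear sequence: 11 steps (1 → 22).

**Step 7.** The aryloxy group donates less than an alkoxy group, and the ortho-methoxy group crowds the alkyne. Thermal oligomerisation of the ynol ether and self-condensation of the pyrone may therefore outrun ring closure. The fallback sets out from phenol 7 and buys ring A instead of building it. Nucleophilic aromatic substitution on 4-fluorobenzaldehyde (K2CO3, DMF, 110 °C) should give 4-[(5,5'-diallyl-2,2'-dimethoxybiphenyl-3-yl)oxy]benzaldehyde F1. NaBH4 in MeOH at 0 °C then reduces it to the benzylic alcohol, so the route is rejoined at 17.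

**Step 6.** The terminal ynol ether may be lost through hydration and oligomerisation during work-up, purification and concentration. Any n-BuLi in excess may metalate the allylic–benzylic CH2 groups and cause double-bond migration. The fallback sets out from the acetylide 12 as generated in the flask. It is trapped at −78 °C with Me3SiCl to give 5,5'-diallyl-2,2'-dimethoxy-3-{[(trimethylsilyl)ethynyl]oxy}biphenyl F2, a C-silyl ynol ether that should tolerate chromatography on Et3N-washed silica and storage. Bu4NF in THF at 0 °C frees the alkyne just before use. After extraction into toluene and drying, the solution goes on without concentration, so the route is rejoined at 13.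

**Step 10.** Wurtz-type homocoupling of the activated benzylic bromide and bromine–magnesium exchange may compete with the cross-coupling. The fallback sets out from 18 and replaces the hard organomagnesium and copper system by a neutral Stille coupling. Tributyl(vinyl)stannane and Pd(PPh3)4 in THF at 65 °C should pass through oxidative addition of zerovalent palladium into the benzylic C–Br bond, transmetalation and reductive elimination. This rejoins the route directly at 20. It makes no new compound (none F0).

## Further compounds

F1 | step 7 | 4-[(5,5'-diallyl-2,2'-dimethoxybiphenyl-3-yl)oxy]benzaldehyde | O=Cc1ccc(Oc2cc(CC=C)cc(-c3cc(CC=C)ccc3OC)c2OC)cc1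
F2 | step 6 | 5,5'-diallyl-2,2'-dimethoxy-3-{[(trimethylsilyl)ethynyl]oxy}biphenyl | C[Si](C)(C)C#COc1cc(CC=C)cc(-c2cc(CC=C)ccc2OC)c1OC
F0 | step 10 | none | none
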